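**Conventions.** Locants follow the elemane numbering: ring carbons C5–C10; C4 (with the C15 methylene and the C3 aldehyde) on C5; C11 (with the C13 methylene and the C12 lactone carbonyl) on C7; the C14 methyl and the C1–C2 oxirane on C10. β is the ring face that carries the C10 methyl, α the opposite face. TMSE is 2-(trimethylsilyl)ethyl.

**Assumption.** The target is taken as the open 6-hydroxy enal (its C3/O6 lactol tautomer is in equilibrium with it); C11 of the ester-bearing lactones and the acetal carbon C3 of the lactol intermediates are carried as epimeric mixtures, since neither is a stereocentre of the target.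

## Analysis of the target

The target 33 is an elemanolide: a cyclohexane (C5–C10) trans-fused at C7/C8 to an α-methylene-γ-butyrolactone (C11–C13, O on C8). It has seven stereocentres, six contiguous on the ring plus C1 of the oxirane. In the chair the C10 methyl (β), the C6 hydroxyl (β) and the C9 angelate (α) are axial; the C5 acrolein arm (β), the C7 lactone carbon (β), the lactone oxygen at C8 (α) and the oxiranyl group at C10 (α) are equatorial. C10 is quaternary and cannot be corrected once set. The sensitive groups are two Michael acceptors (methylene lactone and 2-substituted acrolein), whose allylic C7–H and C5–H allow the double bonds to move into conjugation, a terminal epoxide, a (Z)-configured angelate that isomerises to the tiglate, and a free 6β-hydroxyl cis to the lactone arm that could take over the lactone. The difficulty is to place an axial hydroxyl at C6 between two substituted carbons, to set C1 on a freely rotating side chain, and to order the late steps so that none of these groups meets acid, strong base or an oxidant it cannot survive. The strategy rests on one feature: C6 is bonded to C7, and C7 is β to the lactone carbonyl C12. C6 can therefore be joined to C7 as an acyl anion adding to a C7=C11 acceptor, which closes ring C5–C10 and delivers C6 as a ketone for later reduction.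

## Retrosynthetic reasoning

**C11=C13 and C4=C15 (33 ⇒ 31).** Both exocyclic methylene carbons are removed first. They are the most electrophilic parts of 33, and with a ketone at C6 the C7–H and C5–H would be doubly activated and the double bonds would move into the ring or the chain. They are therefore introduced last, together, by Mannich methylenation of the acid lactol 32, which 31 releases on desilylation. This needs C3 as an aldehyde with a CH2 at C4, and C11 carrying a carboxyl group that is lost in the methylenation.

**Oxirane C1–C2 and C2–O (31 ⇒ 30).** The oxirane is cut to the C1 aldehyde and a one-carbon nucleophile that delivers C2, not to a vinyl group and an oxidant. Around the C10–C1 bond only one sector is open: the path past C5 is closed by the equatorial C4 substituent and the path under the ring by the axial C9 oxygen. A reagent must enter between the C10 methyl and C9. An oxidant entering there puts oxygen on that side and should give the C1 epimer; a carbon nucleophile entering there, with the formyl oxygen turned away from the C9–O dipole, puts C2 on that side and gives the (1R)-oxirane.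

**Ester C–O at C9 (30 ⇒ 28 + 29).** The angelate is attached after the oxidative alkene cleavage, because that oxidant would attack it, and before the methylene transfer, because a free C9 hydroxyl would hydrogen-bond to the aldehyde and reverse its preferred rotamer. In 28 the C6 oxygen is tied up in the lactol acetal, so the C9 hydroxyl is the only free alcohol and no selectivity between the two axial hydroxyls is needed.

**C1=O and C3=O (28 ⇒ 27 ⇒ 25).** Both aldehydes are cut back to terminal alkenes, the vinyl group on C10 and an allyl group on C5, cleaved in one operation. The two aldehydes differ at once: only C3 can reach the cis 6β-hydroxyl and closes to a lactol, which is then silylated.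

**C6–H (25 ⇒ 24).** The axial alcohol comes from a ketone by hydride attack on the face opposite the axial C10 methyl. The lactone must already be closed on O8, otherwise the new hydroxyl would lactonise.

**Lactone O8–C12 (24 ⇒ 22).** Removal of the 8,9-acetonide frees the equatorial C8 hydroxyl next to the malonate, and one ester closes the trans-lactone. The C9 hydroxyl is trans to the C7 arm across the ring and cannot compete.

**C5–C4 (22 ⇒ 20).** The C5 arm is cut to an allyl group on a ketone enolate. An aldol with a ketone at this neopentyl position would be reversible, and the later dehydration and allylic oxidation would not be regioselective. Allylation is irreversible and C5 can be equilibrated to the equatorial isomer next to the ketone.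

**C6–C7 (20 ⇒ 19), the key disconnection.** Cutting C6–C7 opens the ring to an aldehyde tethered to an alkylidene malonate. The forward step must close a six-membered ring from an aliphatic aldehyde and set C7; the quaternary C10 and the cis-dioxolane preorganise the chain, and C7 is under thermodynamic control.

**C6=O and C7=C11 (19 ⇒ 18 ⇒ 14 + 17).** The aldehyde is masked as a terminal alkyne (C5≡C6), which is inert to the acid used in the protecting-group exchange. An acetal at C6 would be captured there by the free C9 hydroxyl as a five-membered cyclic acetal. The acceptor comes from the C7 aldehyde 14 and malonate 17; TMSE esters are chosen because the remaining ester must later be cleaved next to an epoxide, an angelate and a lactone.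

**Ester C–O bonds of the malonate (17 ⇒ 15 + 16).** Both ester bonds of 17 are cut to the bis-acid chloride 15 and two equivalents of alcohol 16, so that the symmetrical diester is made in one acylation.

**Protecting-group exchange (14 ⇒ 9).** The 7,8-acetonide of 9 is exchanged for the 8,9-acetonide so that C7 can be oxidised; the internal cis-dioxolane does not form by equilibration, hence the detour through triol 10 and silyl ether 11.

**C9–C10 (9 ⇒ 6 + 7).** Allylboration of aldehyde 7 with the γ,γ-disubstituted allylboronate 6 forms C9–C10 and sets both centres in a closed transition state. C8 comes from 7.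

**C–B (6 ⇒ 1).** The Z geometry that fixes C10 is bought with alcohol 1; a ketone olefination would give an E/Z mixture.

## Alternatives that were turned down

**Alternative 1: enone–cyclobutene photocycloaddition.**
- Disconnection: C5–C4 and C10–C1 are cut together.
- Key step: irradiation of a ring enone (C9 carbonyl, C10=C5) with 1-methylcyclobutene A2 should give photoadduct A1, whose bicyclo[2.2.0]hexane later opens thermally to the vinyl and isopropenyl arms.
- For: the ring and C7 come from the chiral pool, one step forms two C–C bonds and the quaternary C10, and the C5 arm arrives complete. On step count to the carbon skeleton and on the C5 arm this plan is stronger than the chosen one.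
- Against: head-to-tail regiochemistry is not enforced by polarisation of a trisubstituted cyclobutene such as A2. The face of addition sets C5 and C10 together and C10 cannot be corrected. The cycloreversion needs heat on a β-silyloxy ketone. Afterwards the C9 ketone must become an axial alcohol next to C10, the saturated α-methyl lactone of A1 must be dehydrogenated to the exocyclic isomer, and the C1 problem remains.
- Comparison: the chosen route fixes C9 and C10 through a closed transition state from a defined alkene geometry, and carries C12 at the acid oxidation level from the start.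

**Alternative 2: nitrile oxide cycloaddition.**
- Disconnection: C5–C6 (and O–C4).
- Key step: a C6 nitrile oxide adds across a trisubstituted C5=C4 alkene to give the fused isoxazoline A3.
- For: intramolecular nitrile oxide cycloadditions are dependable, C6 emerges at the ketone level after N–O cleavage, and the C5 arm carbons are already attached. It is as strong as the chosen plan on the C6 ketone logic and stronger on the C5 arm.
- Against: A3 shows what is left. C7 carries an isopropenyl group whose methyl must be oxidised to the C12 carboxyl, and the C4 carbinol must be dehydrated away from conjugation and oxidised at a methyl, so two similar allylic oxidations are needed. The C7 stereocentre sits α to the oxime carbon in the acyclic precursor. The dipolarophile is trisubstituted and next to C10, and C5 is set with no clear bias.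
- Comparison: the chosen route sets C7 in the ring closure under thermodynamic control and has C11–C12 in place as a malonate.

**Alternative 3: carbonyl-ene closure.**
- Disconnection: C7–C8.
- Key step: a Lewis-acid-activated C8 aldehyde is attacked by a trisubstituted C7=C11 alkene with hydrogen transfer, giving cyclohexanol A4.
- For: the chair transition state of such closures is well understood and gives trans C7/C8. A4 already carries the C5 arm, both oxygens at C6 and C9, and C11=C13. No later C–C bond formation at C5 and no C6 reduction are needed, which is stronger than the chosen plan.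
- Against: the acyclic aldehyde needs C5, C6, C9 and C10 set beforehand in a long linear sequence. The α-alkoxy aldehyde can chelate the Lewis acid. Three alkenes compete as ene or Prins partners, and the C12 methyl must later be raised to an acid in the presence of two other allylic systems.
- Comparison: the chosen route offers a short precursor and avoids late allylic oxidation, at the price of functionalising C5 and C6 after ring closure.

Key step: step 13

## Route

Step 1
Reactants: 1 (Z)-3-methylpent-2-en-4-yn-1-ol
Product: 3 (Z)-3-methyl-5-(trimethylsilyl)pent-2-en-4-yn-1-ol, via bis-silyl ether 2 (not isolated)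
Conditions: EtMgBr (2.2 equiv), THF, 0 to 40 °C; Me3SiCl (2.3 equiv), 0 °C to rt; then 1 M HCl, rt
Reagents that add atoms: chlorotrimethylsilane, C[Si](C)(C)Cl
Why: Double deprotonation (O–H and acetylenic C–H) and silylation of both sites, then selective hydrolysis of the labile O–Si bond, is the standard C-silylation of a hydroxy alkyne; the cap keeps the alkyne out of the palladium step and the Z alkene is untouched.

Step 2
Reactants: 3 (Z)-3-methyl-5-(trimethylsilyl)pent-2-en-4-yn-1-ol
Product: 5 (Z)-(5-chloro-3-methylpent-3-en-1-yn-1-yl)trimethylsilane, via allylic mesylate 4 (not isolated)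
Conditions: MsCl, 2,4,6-collidine, LiCl, DMF, 0 °C
Reagents that add atoms: lithium chloride, [Li+].[Cl-]
Why: Collington–Meyers chlorination: the primary allylic mesylate is displaced by chloride in an SN2 step at low temperature, without allylic transposition or Z/E isomerisation.

Step 3
Reactants: 5 (Z)-(5-chloro-3-methylpent-3-en-1-yn-1-yl)trimethylsilane
Product: 6 (Z)-4,4,5,5-tetramethyl-2-[3-methyl-5-(trimethylsilyl)pent-2-en-4-yn-1-yl]-1,3,2-dioxaborolane
Conditions: B2pin2 (1.1 equiv), Pd2(dba)3 (2.5 mol %), THF, 60 °C
Reagents that add atoms: bis(pinacolato)diboron, CC1(C)OB(OC1(C)C)B1OC(C)(C)C(C)(C)O1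
Why: Palladium-catalysed borylation of an allylic chloride: oxidative addition to zerovalent palladium, transmetalation with the diboron and C–B reductive elimination at the unsubstituted terminus give the linear allylboronate; the geometry should be kept because syn/anti exchange would need a σ-bond at the fully substituted terminus.

Step 4
Reactants: 6 (Z)-4,4,5,5-tetramethyl-2-[3-methyl-5-(trimethylsilyl)pent-2-en-4-yn-1-yl]-1,3,2-dioxaborolane; 7 (R)-2,2-dimethyl-1,3-dioxolane-4-carbaldehyde
Product: 9 (1S,2S)-1-[(4R)-2,2-dimethyl-1,3-dioxolan-4-yl]-2-methyl-2-[(trimethylsilyl)ethynyl]but-3-en-1-ol, via pinacol borate 8 (not isolated)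
Conditions: toluene (1 M), 23 to 40 °C; then aqueous NaHCO3
Reagents that add atoms: none
Why: Allylboration through a closed chair transition state with the aldehyde substituent equatorial transfers the alkene geometry to C10: the methyl (trans to CH2B) ends anti and the alkynyl group (cis to CH2B) syn to the new C9 hydroxyl. The cis γ-substituent also enforces Felkin (8,9-anti) addition to the α-alkoxy aldehyde, so C9 follows from C8 of 7.

Step 5
Reactants: 9 (1S,2S)-1-[(4R)-2,2-dimethyl-1,3-dioxolan-4-yl]-2-methyl-2-[(trimethylsilyl)ethynyl]but-3-en-1-ol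
Product: 10 (2R,3S,4S)-4-methyl-4-[(trimethylsilyl)ethynyl]hex-5-ene-1,2,3-triol
Conditions: AcOH/H2O (4:1), 40 °C
Reagents that add atoms: none
Why: Acid hydrolysis of the terminal acetonide; the alkynylsilane and the alkene are inert, and with an alkyne at C5–C6 there is no latent aldehyde that the free C9 hydroxyl could trap.

Step 6
Reactants: 10 (2R,3S,4S)-4-methyl-4-[(trimethylsilyl)ethynyl]hex-5-ene-1,2,3-triol
Product: 11 (2R,3S,4S)-1-[(tert-butyldimethylsilyl)oxy]-4-methyl-4-[(trimethylsilyl)ethynyl]hex-5-ene-2,3-diol
Conditions: TBSCl (1.05 equiv), imidazole, CH2Cl2, 0 °C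
Reagents that add atoms: tert-butylchlorodimethylsilane, CC(C)(C)[Si](C)(C)Cl
Why: Silylation of the primary C7 hydroxyl in the presence of two secondary ones, one of them neopentyl, is selective with one equivalent at 0 °C.

Step 7
Reactants: 11 (2R,3S,4S)-1-[(tert-butyldimethylsilyl)oxy]-4-methyl-4-[(trimethylsilyl)ethynyl]hex-5-ene-2,3-diol
Product: 12 tert-butyl{[(4R,5S)-2,2-dimethyl-5-[(3S)-3-methyl-5-(trimethylsilyl)pent-1-en-4-yn-3-yl]-1,3-dioxolan-4-yl]methoxy}dimethylsilane
Conditions: Me2C(OMe)2, PPTS (cat.), CH2Cl2, rt
Reagents that add atoms: 2,2-dimethoxypropane, COC(C)(C)OC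
Why: Acid-catalysed transketalisation ties the 8,9-diol into the cis-dioxolane, which later holds C7 and C10 on the same side for the ring closure.

Step 8
Reactants: 12 tert-butyl{[(4R,5S)-2,2-dimethyl-5-[(3S)-3-methyl-5-(trimethylsilyl)pent-1-en-4-yn-3-yl]-1,3-dioxolan-4-yl]methoxy}dimethylsilane
Product: 13 [(4R,5S)-2,2-dimethyl-5-[(3S)-3-methylpent-1-en-4-yn-3-yl]-1,3-dioxolan-4-yl]methanol
Conditions: Bu4NF (2.5 equiv), THF, 0 °C to rt
Reagents that add atoms: none
Why: Fluoride removes the primary silyl ether and the alkynyl silane in one operation; the acetonide is inert.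

Step 9
Reactants: 13 [(4R,5S)-2,2-dimethyl-5-[(3S)-3-methylpent-1-en-4-yn-3-yl]-1,3-dioxolan-4-yl]methanol
Product: 14 (4S,5S)-2,2-dimethyl-5-[(3S)-3-methylpent-1-en-4-yn-3-yl]-1,3-dioxolane-4-carbaldehyde
Conditions: Dess–Martin periodinane, CH2Cl2, 0 °C to rt; used crude
Reagents that add atoms: none
Why: Dess–Martin oxidation under near-neutral conditions gives the α-alkoxy aldehyde without epimerising C8 (the descriptor changes only through the priority rules).

Step 10
Reactants: 15 malonyl dichloride; 16 2-(trimethylsilyl)ethanol
Product: 17 bis[2-(trimethylsilyl)ethyl] malonate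
Conditions: 16 (2.1 equiv in all), pyridine (2.2 equiv), CH2Cl2, −10 °C to rt
Reagents that add atoms: 2-(trimethylsilyl)ethanol (second equivalent), C[Si](C)(C)CCO
Why: Twofold acylation: each acid chloride group of 15 takes one molecule of alcohol 16, so two equivalents of the alcohol are built into the symmetrical diester, with pyridine taking up the HCl. The TMSE ester can later be cleaved by fluoride next to an epoxide, an angelate and a lactone, which a methyl ester could not.

Step 11
Reactants: 14 (4S,5S)-2,2-dimethyl-5-[(3S)-3-methylpent-1-en-4-yn-3-yl]-1,3-dioxolane-4-carbaldehyde; 17 bis[2-(trimethylsilyl)ethyl] malonate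
Product: 18 bis[2-(trimethylsilyl)ethyl] 2-{[(4R,5S)-2,2-dimethyl-5-[(3S)-3-methylpent-1-en-4-yn-3-yl]-1,3-dioxolan-4-yl]methylidene}propanedioate
Conditions: piperidine (10 mol %), AcOH (10 mol %), 4 Å molecular sieves, CH2Cl2, rt
Reagents that add atoms: none
Why: Knoevenagel condensation through the iminium ion and dehydration; the symmetrical malonate gives one alkylidene isomer, and buffered amine at room temperature limits epimerisation at C8.

Step 12
Reactants: 18 bis[2-(trimethylsilyl)ethyl] 2-{[(4R,5S)-2,2-dimethyl-5-[(3S)-3-methylpent-1-en-4-yn-3-yl]-1,3-dioxolan-4-yl]methylidene}propanedioate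
Product: 19 bis[2-(trimethylsilyl)ethyl] 2-{[(4R,5S)-2,2-dimethyl-5-[(3R)-3-methyl-1-oxopent-4-en-3-yl]-1,3-dioxolan-4-yl]methylidene}propanedioate
Conditions: [CpRu(NCMe)3]PF6 (5 mol %), 2-(diphenylphosphino)-6-(2,4,6-triisopropylphenyl)pyridine (10 mol %), acetone/H2O (4:1), 60 °C
Reagents that add atoms: water, O
Why: Ruthenium-catalysed anti-Markovnikov hydration of a terminal alkyne through a vinylidene complex, with the pyridylphosphine delivering water to the α-carbon, gives the C6 aldehyde under neutral conditions that leave the vinyl group, the acetonide and the alkylidene malonate alone.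

Step 13
Reactants: 19 bis[2-(trimethylsilyl)ethyl] 2-{[(4R,5S)-2,2-dimethyl-5-[(3R)-3-methyl-1-oxopent-4-en-3-yl]-1,3-dioxolan-4-yl]methylidene}propanedioate
Product: 20 cyclohexan-6-one with 7β-CH(CO2TMSE)2 (H7α) and 8α,9α-O-isopropylidene and 10β-methyl and 10α-vinyl groups
Conditions: 2-(pentafluorophenyl)-6,7-dihydro-5H-pyrrolo[2,1-c][1,2,4]triazol-2-ium tetrafluoroborate (20 mol %), KN(SiMe3)2 (18 mol %), toluene, 23 °C
Reagents that add atoms: none
Why: The free carbene adds to the C6 aldehyde and proton transfer gives the nucleophilic enaminol, whose C6 adds to C7, the β-carbon of the doubly activated C7=C11 bond; proton transfer and loss of the carbene release the C6 ketone, which is the intramolecular Stetter reaction of an aliphatic aldehyde with an alkylidene malonate. The cyclohexanone closes in a 6-exo-trig mode, helped by the quaternary C10 and by the cis-dioxolane that already holds C7 and C10 gauche. The one new stereocentre, C7, is set by the substrate: in the chair-like closure O8 is equatorial, O9 and the C10 methyl are axial, and the malonate takes the equatorial position trans to O8. Because C7–H lies α to the new ketone, an axial epimer can equilibrate under the conditions to the same equatorial isomer, which is the configuration of the target. The step needs acyl-anion addition to win over benzoin or aldol pathways and over γ-deprotonation at C8; the electron-poor N-aryl catalyst and a base charge below the catalyst charge serve this. C5 is a methylene group, so no α-stereocentre can be scrambled, and the equatorial C8–O bond is not aligned for β-elimination from a C6 enolate.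

Step 14
Reactants: 20 cyclohexan-6-one with 7β-CH(CO2TMSE)2 (H7α) and 8α,9α-O-isopropylidene and 10β-methyl and 10α-vinyl groups
Product: 22 5β-allyl derivative of 20 (H5α; allyl equatorial), via dilithium dienolate 21 (not isolated)
Conditions: LiN(i-Pr)2 (2.2 equiv), THF, −78 to −40 °C; allyl bromide (1.1 equiv), DMPU, −78 to −20 °C; then DBU (0.2 equiv), CH2Cl2, rt
Reagents that add atoms: allyl bromide, C=CCBr
Why: Dianion alkylation: the first equivalent of base forms the malonate enolate, which protects C11–H and disfavours deprotonation at the adjacent C7, so the second enolises the ketone toward C5, and this more basic enolate is the one that reacts with allyl bromide. C5 is epimerisable next to the ketone and DBU equilibrates it to the equatorial β-allyl isomer, which avoids a 1,3-diaxial contact with the axial C9 oxygen.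

Step 15
Reactants: 22 5β-allyl derivative of 20 (H5α; allyl equatorial)
Product: 24 trans-fused 8,12-lactone with 11-CO2TMSE and 6-oxo and 9α-hydroxy and 5β-allyl and 10β-methyl and 10α-vinyl groups, via diol 23 (not isolated)
Conditions: AcOH/H2O (4:1), 50 °C; then PPTS (cat.), toluene, 60 °C
Reagents that add atoms: none
Why: Aqueous acid removes the acetonide and the equatorial C8 hydroxyl closes the trans-fused five-membered lactone onto the neighbouring malonate ester by acid-catalysed transesterification. The axial C9 hydroxyl is trans to the C7 arm across the ring and C6 is still a ketone, so only the 8,12-lactone can form.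

Step 16
Reactants: 24 trans-fused 8,12-lactone with 11-CO2TMSE and 6-oxo and 9α-hydroxy and 5β-allyl and 10β-methyl and 10α-vinyl groups
Product: 25 6β,9α-diol (6β-hydroxy axial; otherwise as 24)
Conditions: LiBH(s-Bu)3 (3.3 equiv), THF, −78 °C; then pH 7 buffer
Reagents that add atoms: none
Why: Hindered hydride reduction of a cyclohexanone: the axial C10 methyl blocks the β face, so the hydride attacks C6 along the equatorial direction from the α face and gives the axial 6β-alcohol; the first equivalents are consumed by the C9 hydroxyl and the acidic C11–H, whose enolate also shields the lactone. The C6 alkoxide cannot reach the lactone carbonyl, which is tied to the α-oxygen at C8 on the far side of C7, so the lactone should not migrate.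

Step 17
Reactants: 25 6β,9α-diol (6β-hydroxy axial; otherwise as 24)
Product: 27 C3/O6 lactol (cis-fused 2-hydroxytetrahydrofuran on C5–C6) with a free C1 aldehyde on C10 and 9α-hydroxy group, via hydroxy dialdehyde 26 (not isolated)
Conditions: O3, CH2Cl2/MeOH (5:1), −78 °C; then PPh3, −78 °C to rt
Reagents that add atoms: ozone, [O-][O+]=O
Why: Ozonolysis with reductive work-up cleaves the two monosubstituted alkenes, the only C=C bonds present; the C3 aldehyde is trapped at once by the cis 6β-hydroxyl as a five-membered lactol, while the neopentyl C1 aldehyde cannot cyclise and stays free.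

Step 18
Reactants: 27 C3/O6 lactol (cis-fused 2-hydroxytetrahydrofuran on C5–C6) with a free C1 aldehyde on C10 and 9α-hydroxy group
Product: 28 O-tert-butyldimethylsilyl lactol acetal of 27 (9α-hydroxy and C1 aldehyde free)
Conditions: TBSCl (1.1 equiv), imidazole, CH2Cl2, 0 °C
Reagents that add atoms: tert-butylchlorodimethylsilane, CC(C)(C)[Si](C)(C)Cl
Why: Silylation of the reactive lactol hydroxyl in preference to the hindered axial C9 alcohol fixes the C3/O6 mask as a silyl acetal that fluoride, not acid, will remove.

Step 19
Reactants: 28 O-tert-butyldimethylsilyl lactol acetal of 27 (9α-hydroxy and C1 aldehyde free); 29 angelic acid [(Z)-2-methylbut-2-enoic acid]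
Product: 30 9α-angelate of 28 (C1 aldehyde free)
Conditions: 2,4,6-Cl3C6H2COCl, Et3N, toluene, rt; then 28, 80 °C
Reagents that add atoms: none
Why: Yamaguchi-type esterification through the mixed 2,4,6-trichlorobenzoic anhydride, run without DMAP, is the usual way to angelates with little isomerisation to the tiglate; the C9 hydroxyl is the only free alcohol, and the product is a β-acyloxy aldehyde without α-hydrogen that cannot eliminate.

Step 20
Reactants: 30 9α-angelate of 28 (C1 aldehyde free)
Product: 31 (1R)-oxirane: C10 carries the oxiran-2-yl group (otherwise as 30)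
Conditions: Me3S+ I− (3.0 equiv), KN(SiMe3)2 (2.8 equiv), THF/DMSO (4:1), −20 °C; then 30, −40 to 0 °C
Reagents that add atoms: trimethylsulfonium iodide, C[S+](C)C.[I-]
Why: Corey–Chaykovsky reaction: the sulfonium methylide adds irreversibly to the neopentyl C1 aldehyde and the betaine closes to the oxirane (one equivalent of ylide is spent on the acidic C11–H). Of the approach paths around C10, the one past C5 is closed by the equatorial C4 substituent and the one under the ring by the axial C9 ester oxygen, so the ylide should enter between the C10 methyl and C9; with a potassium counter-ion and no hydrogen-bond donor the formyl oxygen turns away from the C9–O dipole, which gives the (1R)-configuration.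

Step 21
Reactants: 31 (1R)-oxirane: C10 carries the oxiran-2-yl group (otherwise as 30)
Product: 33 (3aS,4S,5R,6R,7S,7aR)-4-hydroxy-6-methyl-3-methylidene-6-[(2R)-oxiran-2-yl]-2-oxo-5-(3-oxoprop-1-en-2-yl)octahydro-1-benzofuran-7-yl (2Z)-2-methylbut-2-enoate, via acid lactol 32 (not isolated)
Conditions: Bu4NF (2.2 equiv), THF, 0 °C; then CH2=NMe2+ I− (4 equiv), Et3N, CH2Cl2, 0 to 35 °C
Reagents that add atoms: N,N-dimethylmethyleneiminium iodide, C=[N+](C)C.[I-]
Why: Fluoride cleaves the TMSE ester (loss of ethene and Me3SiF) and the silyl acetal; the half-malonate at C11 and the lactol-masked aldehyde are then aminomethylated by the iminium salt (Mannich reaction) and lose CO2 plus dimethylamine at C11 and dimethylamine at C4, giving the C13 methylene lactone and the C15 acrolein. No strong base or acid touches the epoxide, the angelate or the allylic C5–H and C7–H at this stage.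

## Compound list

1 | (Z)-3-methylpent-2-en-4-yn-1-ol | OC/C=C(/C)C#C | starting material
2 | (Z)-trimethyl{[3-methyl-5-(trimethylsilyl)pent-2-en-4-yn-1-yl]oxy}silane | C[Si](C)(C)OC/C=C(/C)C#C[Si](C)(C)C | intermediate
3 | (Z)-3-methyl-5-(trimethylsilyl)pent-2-en-4-yn-1-ol | OC/C=C(/C)C#C[Si](C)(C)C | intermediate
4 | (Z)-3-methyl-5-(trimethylsilyl)pent-2-en-4-yn-1-yl methanesulfonate | CS(=O)(=O)OC/C=C(/C)C#C[Si](C)(C)C | intermediate
5 | (Z)-(5-chloro-3-methylpent-3-en-1-yn-1-yl)trimethylsilane | ClC/C=C(/C)C#C[Si](C)(C)C | intermediate
6 | (Z)-4,4,5,5-tetramethyl-2-[3-methyl-5-(trimethylsilyl)pent-2-en-4-yn-1-yl]-1,3,2-dioxaborolane | CC1(C)OB(C/C=C(/C)C#C[Si](C)(C)C)OC1(C)C | intermediate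
7 | (R)-2,2-dimethyl-1,3-dioxolane-4-carbaldehyde | O=C[C@H]1COC(C)(C)O1 | starting material
8 | pinacol borate of alcohol 9 (O9–B) | C[Si](C)(C)C#C[C@](C)(C=C)[C@H](OB2OC(C)(C)C(C)(C)O2)[C@H]1COC(C)(C)O1 | intermediate
9 | (1S,2S)-1-[(4R)-2,2-dimethyl-1,3-dioxolan-4-yl]-2-methyl-2-[(trimethylsilyl)ethynyl]but-3-en-1-ol | C[Si](C)(C)C#C[C@](C)(C=C)[C@H](O)[C@H]1COC(C)(C)O1 | intermediate
10 | (2R,3S,4S)-4-methyl-4-[(trimethylsilyl)ethynyl]hex-5-ene-1,2,3-triol | C[Si](C)(C)C#C[C@](C)(C=C)[C@H](O)[C@H](O)CO | intermediate
11 | (2R,3S,4S)-1-[(tert-butyldimethylsilyl)oxy]-4-methyl-4-[(trimethylsilyl)ethynyl]hex-5-ene-2,3-diol | C[Si](C)(C)C#C[C@](C)(C=C)[C@H](O)[C@H](O)CO[Si](C)(C)C(C)(C)C | intermediate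
12 | tert-butyl{[(4R,5S)-2,2-dimethyl-5-[(3S)-3-methyl-5-(trimethylsilyl)pent-1-en-4-yn-3-yl]-1,3-dioxolan-4-yl]methoxy}dimethylsilane | C[Si](C)(C)C#C[C@](C)(C=C)[C@@H]1OC(C)(C)O[C@@H]1CO[Si](C)(C)C(C)(C)C | intermediate
13 | [(4R,5S)-2,2-dimethyl-5-[(3S)-3-methylpent-1-en-4-yn-3-yl]-1,3-dioxolan-4-yl]methanol | C#C[C@](C)(C=C)[C@@H]1OC(C)(C)O[C@@H]1CO | intermediate
14 | (4S,5S)-2,2-dimethyl-5-[(3S)-3-methylpent-1-en-4-yn-3-yl]-1,3-dioxolane-4-carbaldehyde | C#C[C@](C)(C=C)[C@@H]1OC(C)(C)O[C@@H]1C=O | intermediate
15 | malonyl dichloride | O=C(Cl)CC(=O)Cl | starting material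
16 | 2-(trimethylsilyl)ethanol | C[Si](C)(C)CCO | starting material
17 | bis[2-(trimethylsilyl)ethyl] malonate | C[Si](C)(C)CCOC(=O)CC(=O)OCC[Si](C)(C)C | intermediate
18 | bis[2-(trimethylsilyl)ethyl] 2-{[(4R,5S)-2,2-dimethyl-5-[(3S)-3-methylpent-1-en-4-yn-3-yl]-1,3-dioxolan-4-yl]methylidene}propanedioate | C#C[C@](C)(C=C)[C@@H]1OC(C)(C)O[C@@H]1C=C(C(=O)OCC[Si](C)(C)C)C(=O)OCC[Si](C)(C)C | intermediate
19 | bis[2-(trimethylsilyl)ethyl] 2-{[(4R,5S)-2,2-dimethyl-5-[(3R)-3-methyl-1-oxopent-4-en-3-yl]-1,3-dioxolan-4-yl]methylidene}propanedioate (C6 aldehyde tethered to the C7=C11 acceptor) | O=CC[C@](C)(C=C)[C@@H]1OC(C)(C)O[C@@H]1C=C(C(=O)OCC[Si](C)(C)C)C(=O)OCC[Si](C)(C)C | intermediate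
20 | cyclohexan-6-one: 7β-CH(CO2TMSE)2, 8α,9α-O-isopropylidene, 10β-methyl, 10α-vinyl | CC1(C)O[C@@H]2[C@@H](C(C(=O)OCC[Si](C)(C)C)C(=O)OCC[Si](C)(C)C)C(=O)C[C@](C)(C=C)[C@@H]2O1 | intermediate
21 | dilithium dienolate of 20 (malonate enolate and C5=C6 enolate) | [Li+].[Li+].CC1(C)O[C@@H]2[C@@H](C(C(=O)OCC[Si](C)(C)C)=C([O-])OCC[Si](C)(C)C)C([O-])=C[C@](C)(C=C)[C@@H]2O1 | intermediate
22 | 5β-allyl cyclohexan-6-one (otherwise as 20) | CC1(C)O[C@@H]2[C@@H](C(C(=O)OCC[Si](C)(C)C)C(=O)OCC[Si](C)(C)C)C(=O)[C@@H](CC=C)[C@](C)(C=C)[C@@H]2O1 | intermediate
23 | 8α,9α-diol of 22 (acetonide removed) | O[C@@H]1[C@@H](C(C(=O)OCC[Si](C)(C)C)C(=O)OCC[Si](C)(C)C)C(=O)[C@@H](CC=C)[C@](C)(C=C)[C@@H]1O | intermediate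
24 | trans-fused 8,12-lactone: 11-CO2TMSE, 6-oxo, 9α-hydroxy, 5β-allyl, 10β-methyl, 10α-vinyl | C[Si](C)(C)CCOC(=O)C1C(=O)O[C@@H]2[C@@H]1C(=O)[C@@H](CC=C)[C@](C)(C=C)[C@@H]2O | intermediate
25 | 6β,9α-diol lactone (6β-hydroxy axial; otherwise as 24) | C[Si](C)(C)CCOC(=O)C1C(=O)O[C@@H]2[C@@H]1[C@@H](O)[C@@H](CC=C)[C@](C)(C=C)[C@@H]2O | intermediate
26 | open hydroxy dialdehyde: 5β-CH2CHO, 10α-CHO, 6β,9α-diol | C[Si](C)(C)CCOC(=O)C1C(=O)O[C@@H]2[C@@H]1[C@@H](O)[C@@H](CC=O)[C@](C)(C=O)[C@@H]2O | intermediate
27 | C3/O6 lactol with free C1 aldehyde and 9α-hydroxyl | C[Si](C)(C)CCOC(=O)C1C(=O)O[C@@H]2[C@@H]1[C@H]1OC(O)C[C@H]1[C@](C)(C=O)[C@@H]2O | intermediate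
28 | O-TBS lactol acetal with free C1 aldehyde and 9α-hydroxyl | C[Si](C)(C)CCOC(=O)C1C(=O)O[C@@H]2[C@@H]1[C@H]1OC(O[Si](C)(C)C(C)(C)C)C[C@H]1[C@](C)(C=O)[C@@H]2O | intermediate
29 | angelic acid, (Z)-2-methylbut-2-enoic acid | C/C=C(/C)C(=O)O | starting material
30 | 9α-angelate with free C1 aldehyde (otherwise as 28) | C[Si](C)(C)CCOC(=O)C1C(=O)O[C@@H]2[C@@H]1[C@H]1OC(O[Si](C)(C)C(C)(C)C)C[C@H]1[C@](C)(C=O)[C@@H]2OC(=O)/C(C)=C\C | intermediate
31 | (1R)-oxirane (otherwise as 30) | C[Si](C)(C)CCOC(=O)C1C(=O)O[C@@H]2[C@@H]1[C@H]1OC(O[Si](C)(C)C(C)(C)C)C[C@H]1[C@](C)([C@@H]3CO3)[C@@H]2OC(=O)/C(C)=C\C | intermediate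
32 | acid lactol: 11-carboxy lactone, C3/O6 lactol, (1R)-oxirane, 9α-angelate | OC(=O)C1C(=O)O[C@@H]2[C@@H]1[C@H]1OC(O)C[C@H]1[C@](C)([C@@H]3CO3)[C@@H]2OC(=O)/C(C)=C\C | intermediate
33 | (3aS,4S,5R,6R,7S,7aR)-4-hydroxy-6-methyl-3-methylidene-6-[(2R)-oxiran-2-yl]-2-oxo-5-(3-oxoprop-1-en-2-yl)octahydro-1-benzofuran-7-yl (2Z)-2-methylbut-2-enoate | C=C1C(=O)O[C@@H]2[C@@H]1[C@@H](O)[C@@H](C(=C)C=O)[C@](C)([C@@H]1CO1)[C@@H]2OC(=O)/C(C)=C\C | target

## Step count and least certain steps

Total step count: 21. Longest linear sequence: 20 steps (1 to 33 through steps 1–9 and 11–21); step 10 is a one-step side branch.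

**Step 13 (key step).** Most likely failure: ring closure to the six-membered ketone is slow for an aliphatic aldehyde, so self-condensation of the aldehyde and base-induced γ-deprotonation of the acceptor (epimerisation at C8) can take over. Fallback, from 19 back to 20: form the same C6–C7 bond with an acyl radical. NaClO2/NaH2PO4/2-methyl-2-butene oxidises 19 to carboxylic acid F1; PhSeSePh and PBu3 convert it into Se-phenyl selenoester F2; Bu3SnH and AIBN in benzene at 80 °C generate the C6 acyl radical, which closes 6-exo onto C7 of the electron-poor alkene (polarity-matched) and gives 20 after hydrogen transfer; DBU then equilibrates C7.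

**Step 20.** Most likely failure: poor facial selectivity in the methylene transfer, because the result depends on which way the formyl group is turned in the single open approach sector; methylation or side reactions of the C11 enolate are a second risk. Fallback, from 30 back to 31: give up substrate control and separate by catalyst control. The mixture of 31 and its C1 epimer, epimeric oxirane F3, is treated with water (half an equivalent relative to F3) and the enantiomer of (salen)Co(OAc), the acetate of the trivalent cobalt salen complex, that hydrolyses (1S)-oxiranes faster; F3 is converted into diol F4 and 31 is recovered unchanged.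

**Step 14.** Most likely failure: alkylation at the malonate carbon or at oxygen instead of C5, or incomplete enolisation at the hindered C5. Fallback, from 20 back to 22: neutral Stork alkylation. Pyrrolidine with 4 Å molecular sieves and a trace of TsOH in benzene at 60 °C gives the less substituted enamine F5 (C5=C6); allyl bromide in MeCN, hydrolysis with aqueous AcOH/NaOAc and DBU equilibration give 22 without any strong base.

**Step 12.** Most likely failure: slow vinylidene formation at the neopentyl alkyne, with degradation of the alkylidene malonate in hot aqueous acetone. Fallback, from 13 back to 19: hydrate the alkyne before the acceptor exists. Dicyclohexylborane (excess; the hydroxyl consumes one equivalent, and the alkyne reacts before the hindered vinyl group) then NaBO3 gives hydroxy aldehyde F6; HC(OMe)3/PPTS gives dimethyl acetal F7; Dess–Martin oxidation gives aldehyde F8; Knoevenagel condensation with 17 gives alkylidene malonate acetal F9; PPTS in wet acetone releases the aldehyde 19, the acetone preserving the acetonide.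

**Step 19.** Most likely failure: incomplete acylation of the hindered axial alcohol, Z to E isomerisation of the acyl group, or retro-aldol cleavage of the β-hydroxy aldehyde under hot amine base. Fallback, from 28 back to 30: make the ester by alkoxycarbonylation instead of carboxyl activation. (Z)-2-Bromobut-2-ene, CO (1 atm), Pd(PPh3)4 and Et3N in toluene at 70 °C form the acylpalladium species with retention of alkene geometry (oxidative addition to zerovalent palladium, CO insertion), and the C9 hydroxyl captures it; no new compound is made.

## Further compounds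

F1 | step 13 | carboxylic acid from 19 (C6 as CO2H; otherwise as 19) | OC(=O)C[C@](C)(C=C)[C@@H]1OC(C)(C)O[C@@H]1C=C(C(=O)OCC[Si](C)(C)C)C(=O)OCC[Si](C)(C)C
F2 | step 13 | Se-phenyl selenoester of F1 | O=C([Se]c1ccccc1)C[C@](C)(C=C)[C@@H]1OC(C)(C)O[C@@H]1C=C(C(=O)OCC[Si](C)(C)C)C(=O)OCC[Si](C)(C)C
F3 | step 20 | (1S)-oxirane, C1 epimer of 31 | C[Si](C)(C)CCOC(=O)C1C(=O)O[C@@H]2[C@@H]1[C@H]1OC(O[Si](C)(C)C(C)(C)C)C[C@H]1[C@](C)([C@H]3CO3)[C@@H]2OC(=O)/C(C)=C\C
F4 | step 20 | (1S)-1,2-diol from hydrolysis of F3 | C[Si](C)(C)CCOC(=O)C1C(=O)O[C@@H]2[C@@H]1[C@H]1OC(O[Si](C)(C)C(C)(C)C)C[C@H]1[C@](C)([C@H](O)CO)[C@@H]2OC(=O)/C(C)=C\C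
F5 | step 14 | pyrrolidine enamine of 20 (C5=C6) | CC1(C)O[C@@H]2[C@@H](C(C(=O)OCC[Si](C)(C)C)C(=O)OCC[Si](C)(C)C)C(N3CCCC3)=C[C@](C)(C=C)[C@@H]2O1
F6 | step 12 | hydroxy aldehyde from 13 (C6 aldehyde, C7 alcohol) | O=CC[C@](C)(C=C)[C@@H]1OC(C)(C)O[C@@H]1CO
F7 | step 12 | dimethyl acetal of F6 | COC(OC)C[C@](C)(C=C)[C@@H]1OC(C)(C)O[C@@H]1CO
F8 | step 12 | C7 aldehyde with C6 dimethyl acetal | COC(OC)C[C@](C)(C=C)[C@@H]1OC(C)(C)O[C@@H]1C=O
F9 | step 12 | alkylidene malonate with C6 dimethyl acetal | COC(OC)C[C@](C)(C=C)[C@@H]1OC(C)(C)O[C@@H]1C=C(C(=O)OCC[Si](C)(C)C)C(=O)OCC[Si](C)(C)C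
F0 | step 19 | none | none
A1 | alternative 1 | head-to-tail enone–cyclobutene photoadduct with a bicyclo[2.2.0]hexane fused to the 9-oxo 6-silyloxy α-methyl lactone | C[C@H]1C(=O)O[C@@H]2[C@@H]1[C@@H](O[Si](C)(C)C(C)(C)C)[C@H]([C@@]3(C)CC[C@H]34)[C@@]4(C)C2=O
A2 | alternative 1 | 1-methylcyclobutene | CC1=CCC1
A3 | alternative 2 | cyclohexane-fused isoxazoline from the nitrile oxide cycloaddition | CC1(C)O[C@@H]2[C@@H](C(C)=C)C3=NOC(C)(C)[C@H]3[C@](C)(C(OC)OC)[C@@H]2O1
A4 | alternative 3 | cyclohexanol from the carbonyl-ene closure (trans C7 isopropenyl and C8 hydroxyl) | O[C@@H]1[C@@H](C(C)=C)[C@@H](O[Si](C)(C)C(C)(C)C)[C@@H](C(=C)COC(=O)C(C)(C)C)[C@](C)(C=C)[C@@H]1OCc1ccc(OC)cc1
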